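The cyclohexene ring of the target (C3a–C4–C5–C6=C7–C7a, indene numbering) is a Diels–Alder retron: its C6=C7 double bond lies between the ring-fusion bond C3a–C7a, shared with the cyclopentanone ring, and the C4–C5 bond joining the two quaternary carbons. Both bonds are made in one intramolecular [4+2] cycloaddition of an acyclic tetraenal, generated in the same flask by Wittig olefination; it closes both rings and sets four stereocenters. The precursor is a linear chain whose only stereocenters are an ethyl/silyloxy/ethyl triad; allylic strain against the ethyl groups on diene and dienophile relays it to the new centers, and C2 is finally oxidised to the ketone.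

Key step: step 10

Assumption: the N-butanoyl oxazolidinone of step 1 and the α-ethyl formyl ylide of steps 6, 7 and 10 are taken as catalogue reagents.

Step 1
Reactants: 1 (R)-4-benzyl-3-butanoyl-1,3-oxazolidin-2-one; 2 2-ethylacrolein (2-methylidenebutanal)
Product: 3 (4R)-4-benzyl-3-[(2R,3R)-2-ethyl-3-hydroxy-4-methylidenehexanoyl]-1,3-oxazolidin-2-one
Conditions: Bu2BOTf, Et3N, CH2Cl2, 0 °C; then 2, −78 to 0 °C; then H2O2, MeOH, pH 7 buffer, 0 °C
Reagents that add atoms: none
Why: Evans syn aldol addition: the Z-boron enolate of 1 reacts through a closed chair transition state on the face opposite the benzyl group, which should set the 2R ethyl and 3R hydroxyl centers (syn) together, while the α-branched enal 2 cannot enolise and adds only at the carbonyl.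

Step 2
Reactants: 3 (4R)-4-benzyl-3-[(2R,3R)-2-ethyl-3-hydroxy-4-methylidenehexanoyl]-1,3-oxazolidin-2-one
Product: 4 (2R,3R)-2-ethyl-3-hydroxy-N-methoxy-N-methyl-4-methylidenehexanamide
Conditions: MeO(Me)NH·HCl, AlMe3, CH2Cl2, −20 to 0 °C
Reagents that add atoms: N,O-dimethylhydroxylamine hydrochloride, CNOC.Cl
Why: Weinreb amide formation by aluminium amide transamination, which is assisted by the free β-hydroxyl group and should release the auxiliary without epimerising the α-center.

Step 3
Reactants: 4 (2R,3R)-2-ethyl-3-hydroxy-N-methoxy-N-methyl-4-methylidenehexanamide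
Product: 5 (2R,3R)-2-ethyl-N-methoxy-N-methyl-4-methylidene-3-(triethylsilyloxy)hexanamide
Conditions: Et3SiOTf, 2,6-lutidine, CH2Cl2, −78 to 0 °C
Reagents that add atoms: triethylsilyl trifluoromethanesulfonate, CC[Si](CC)(CC)OS(=O)(=O)C(F)(F)F
Why: Silyl ether formation with the reactive triflate caps the hindered secondary alcohol as a triethylsilyl ether that withstands borane, ylides, amide bases and iBu2AlH but is cleaved by the aqueous acid of step 11.

Step 4
Reactants: 5 (2R,3R)-2-ethyl-N-methoxy-N-methyl-4-methylidene-3-(triethylsilyloxy)hexanamide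
Product: 7 (2R,3S,4S)-2,4-diethyl-5-hydroxy-N-methoxy-N-methyl-3-(triethylsilyloxy)pentanamide, via alkylborane 6 (not isolated)
Conditions: 9-BBN, THF, 0 °C to rt; then NaOH, H2O2, 0 °C
Reagents that add atoms: hydrogen peroxide, OO
Why: Hydroboration–oxidation: 9-BBN adds to the terminal carbon of the 1,1-disubstituted alkene on the face dictated by minimised allylic strain at the silyloxy-bearing carbon, which should set the new C4 center anti to the C3 oxygen and hence anti to the C2 ethyl group along the chain, and the C–B bond is oxidised with retention.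

Step 5
Reactants: 7 (2R,3S,4S)-2,4-diethyl-5-hydroxy-N-methoxy-N-methyl-3-(triethylsilyloxy)pentanamide
Product: 8 (2R,3S,4R)-2,4-diethyl-N-methoxy-N-methyl-5-oxo-3-(triethylsilyloxy)pentanamide
Conditions: Dess–Martin periodinane, NaHCO3, CH2Cl2, 0 °C to rt
Reagents that add atoms: none
Why: Dess–Martin oxidation under buffered, non-epimerising conditions converts the primary alcohol to the α-branched aldehyde, which is used at once.

Step 6
Reactants: 8 (2R,3S,4R)-2,4-diethyl-N-methoxy-N-methyl-5-oxo-3-(triethylsilyloxy)pentanamide; 9 2-(triphenylphosphoranylidene)butanal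
Product: 10 (2R,3S,4S,5E)-2,4,6-triethyl-N-methoxy-N-methyl-7-oxo-3-(triethylsilyloxy)hept-5-enamide
Conditions: PhMe, 80 °C
Reagents that add atoms: none
Why: Wittig olefination with the stabilised formyl ylide is E-selective, placing the chain cis to the ethyl group, and should stop after one homologation because the α-ethyl enal formed is far less electrophilic than the aliphatic aldehyde.

Step 7
Reactants: 10 (2R,3S,4S,5E)-2,4,6-triethyl-N-methoxy-N-methyl-7-oxo-3-(triethylsilyloxy)hept-5-enamide; 9 2-(triphenylphosphoranylidene)butanal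
Product: 11 (2R,3S,4S,5E,7E)-2,4,6,8-tetraethyl-N-methoxy-N-methyl-9-oxo-3-(triethylsilyloxy)nona-5,7-dienamide
Conditions: 9 (excess), PhMe, 110 °C
Reagents that add atoms: none
Why: A second Wittig olefination with the same ylide under more forcing conditions extends the enal to the (5E,7E)-dienal, again with the formyl group trans to the chain.

Step 8
Reactants: 11 (2R,3S,4S,5E,7E)-2,4,6,8-tetraethyl-N-methoxy-N-methyl-9-oxo-3-(triethylsilyloxy)nona-5,7-dienamide; 12 diethyl benzylphosphonate
Product: 13 (2R,3S,4S,5E,7E,9E)-2,4,6,8-tetraethyl-N-methoxy-N-methyl-10-phenyl-3-(triethylsilyloxy)deca-5,7,9-trienamide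
Conditions: 12, NaN(SiMe3)2, THF, −78 °C; then 11, −78 to 0 °C
Reagents that add atoms: none
Why: Horner–Wadsworth–Emmons olefination with the preformed benzylphosphonate anion should give the E-styryl terminus and leave the Weinreb amide and the stereocenters untouched at low temperature.

Step 9
Reactants: 13 (2R,3S,4S,5E,7E,9E)-2,4,6,8-tetraethyl-N-methoxy-N-methyl-10-phenyl-3-(triethylsilyloxy)deca-5,7,9-trienamide
Product: 14 (2R,3S,4S,5E,7E,9E)-2,4,6,8-tetraethyl-10-phenyl-3-(triethylsilyloxy)deca-5,7,9-trienal
Conditions: iBu2AlH, THF, −78 °C; aqueous sodium potassium tartrate work-up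
Reagents that add atoms: none
Why: Reduction of the Weinreb amide with iBu2AlH stops at the aldehyde because the chelated tetrahedral intermediate collapses only on work-up, and the α-center is not disturbed at −78 °C.

Step 10
Reactants: 14 (2R,3S,4S,5E,7E,9E)-2,4,6,8-tetraethyl-10-phenyl-3-(triethylsilyloxy)deca-5,7,9-trienal; 9 2-(triphenylphosphoranylidene)butanal
Product: 16 (1S,2S,3S,3aR,4R,5S,7aR)-1,3,4,5,7-pentaethyl-5-[(E)-2-phenylethenyl]-2-(triethylsilyloxy)-2,3,3a,4,5,7a-hexahydro-1H-indene-4-carbaldehyde, via tetraenal 15 (not isolated)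
Conditions: 9 (1.3 equiv), BHT (cat.), PhMe, 80 °C then 110 °C
Reagents that add atoms: none
Why: Wittig olefination of 14 by the stabilised ylide 9 gives the (2E)-enal 15, and on further heating its C2=C3 enal and its C7=C8–C9=C10 diene, held three atoms apart, combine in a concerted suprafacial [4+2] cycloaddition (type 1 intramolecular Diels–Alder reaction; closest known class: thermal Wittig olefination–intramolecular Diels–Alder sequences of nona-1,6,8-triene-type enals). The six-membered ring closes by the cycloaddition itself (new bonds C3–C7 and C2–C10 of 15, which are the ring-fusion bond and the bond between the two quaternary carbons of 16), and the five-membered ring closes in the same event because the three-atom tether C4–C5–C6 is carried across the ring-fusion bond. The quaternary centers C4 and C5 of 16 take their relative configuration from the E geometry of the dienophile and the E,E geometry of the diene (styryl outside, ethyl inside), and the trans ring fusion C3a/C7a follows from the transition state with the formyl group endo and the tether anti. The absolute sense comes from the two ethyl-bearing stereocenters of the tether: each keeps its hydrogen in the plane of the adjacent trisubstituted alkene to avoid 1,3-allylic strain with the cis ethyl group, so the tether can reach only one face of each π system. Because these two centers are anti to each other, only the trans-fused, formyl-endo transition state on that face satisfies both constraints, while every cis-fused alternative forces one ethyl group into an alkene plane; this secures the endo and facial selectivity the step needs. The hindered neopentyl aldehyde of 16 should not react with the remaining ylide.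

Step 11
Reactants: 16 (1S,2S,3S,3aR,4R,5S,7aR)-1,3,4,5,7-pentaethyl-5-[(E)-2-phenylethenyl]-2-(triethylsilyloxy)-2,3,3a,4,5,7a-hexahydro-1H-indene-4-carbaldehyde
Product: 17 (1S,3S,3aR,4R,5S,7aR)-1,3,4,5,7-pentaethyl-2-oxo-5-[(E)-2-phenylethenyl]-2,3,3a,4,5,7a-hexahydro-1H-indene-4-carboxylic acid
Conditions: CrO3, H2SO4, H2O, acetone, 0 °C to rt
Reagents that add atoms: water, O
Why: Jones oxidation: the aqueous acid cleaves the triethylsilyl ether, and chromic acid oxidises the freed secondary alcohol to the ketone and the aldehyde, through its hydrate, to the carboxylic acid, while the two α-ethyl centers of the new ketone already hold the thermodynamically preferred all-trans arrangement.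

Compound list

1 | (R)-4-benzyl-3-butanoyl-1,3-oxazolidin-2-one | CCCC(=O)N1[C@H](Cc2ccccc2)COC1=O | starting material
2 | 2-ethylacrolein (2-methylidenebutanal) | CCC(=C)C=O | starting material
3 | (4R)-4-benzyl-3-[(2R,3R)-2-ethyl-3-hydroxy-4-methylidenehexanoyl]-1,3-oxazolidin-2-one | CCC(=C)[C@H](O)[C@@H](CC)C(=O)N1[C@H](Cc2ccccc2)COC1=O | intermediate
4 | (2R,3R)-2-ethyl-3-hydroxy-N-methoxy-N-methyl-4-methylidenehexanamide | CCC(=C)[C@H](O)[C@@H](CC)C(=O)N(C)OC | intermediate
5 | (2R,3R)-2-ethyl-N-methoxy-N-methyl-4-methylidene-3-(triethylsilyloxy)hexanamide | CCC(=C)[C@H](O[Si](CC)(CC)CC)[C@@H](CC)C(=O)N(C)OC | intermediate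
6 | (2R,3S,4R)-5-(9-borabicyclo[3.3.1]nonan-9-yl)-2,4-diethyl-N-methoxy-N-methyl-3-(triethylsilyloxy)pentanamide | B1(C2CCCC1CCC2)C[C@H](CC)[C@H](O[Si](CC)(CC)CC)[C@@H](CC)C(=O)N(C)OC | intermediate
7 | (2R,3S,4S)-2,4-diethyl-5-hydroxy-N-methoxy-N-methyl-3-(triethylsilyloxy)pentanamide | OC[C@H](CC)[C@H](O[Si](CC)(CC)CC)[C@@H](CC)C(=O)N(C)OC | intermediate
8 | (2R,3S,4R)-2,4-diethyl-N-methoxy-N-methyl-5-oxo-3-(triethylsilyloxy)pentanamide | O=C[C@H](CC)[C@H](O[Si](CC)(CC)CC)[C@@H](CC)C(=O)N(C)OC | intermediate
9 | 2-(triphenylphosphoranylidene)butanal | CCC(C=O)=P(c1ccccc1)(c1ccccc1)c1ccccc1 | starting material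
10 | (2R,3S,4S,5E)-2,4,6-triethyl-N-methoxy-N-methyl-7-oxo-3-(triethylsilyloxy)hept-5-enamide | O=C/C(CC)=C/[C@H](CC)[C@H](O[Si](CC)(CC)CC)[C@@H](CC)C(=O)N(C)OC | intermediate
11 | (2R,3S,4S,5E,7E)-2,4,6,8-tetraethyl-N-methoxy-N-methyl-9-oxo-3-(triethylsilyloxy)nona-5,7-dienamide | O=C/C(CC)=C/C(CC)=C/[C@H](CC)[C@H](O[Si](CC)(CC)CC)[C@@H](CC)C(=O)N(C)OC | intermediate
12 | diethyl benzylphosphonate | CCOP(=O)(Cc1ccccc1)OCC | starting material
13 | (2R,3S,4S,5E,7E,9E)-2,4,6,8-tetraethyl-N-methoxy-N-methyl-10-phenyl-3-(triethylsilyloxy)deca-5,7,9-trienamide | c1ccccc1/C=C/C(CC)=C/C(CC)=C/[C@H](CC)[C@H](O[Si](CC)(CC)CC)[C@@H](CC)C(=O)N(C)OC | intermediate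
14 | (2R,3S,4S,5E,7E,9E)-2,4,6,8-tetraethyl-10-phenyl-3-(triethylsilyloxy)deca-5,7,9-trienal | c1ccccc1/C=C/C(CC)=C/C(CC)=C/[C@H](CC)[C@H](O[Si](CC)(CC)CC)[C@@H](CC)C=O | intermediate
15 | (2E,4S,5S,6S,7E,9E,11E)-2,4,6,8,10-pentaethyl-12-phenyl-5-(triethylsilyloxy)dodeca-2,7,9,11-tetraenal | c1ccccc1/C=C/C(CC)=C/C(CC)=C/[C@H](CC)[C@H](O[Si](CC)(CC)CC)[C@@H](CC)/C=C(\CC)C=O | intermediate
16 | (1S,2S,3S,3aR,4R,5S,7aR)-1,3,4,5,7-pentaethyl-5-[(E)-2-phenylethenyl]-2-(triethylsilyloxy)-2,3,3a,4,5,7a-hexahydro-1H-indene-4-carbaldehyde | CCC1=C[C@@](/C=C/c2ccccc2)(CC)[C@](CC)(C=O)[C@@H]2[C@@H]1[C@H](CC)[C@H](O[Si](CC)(CC)CC)[C@H]2CC | intermediate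
17 | (1S,3S,3aR,4R,5S,7aR)-1,3,4,5,7-pentaethyl-2-oxo-5-[(E)-2-phenylethenyl]-2,3,3a,4,5,7a-hexahydro-1H-indene-4-carboxylic acid | CCC1=C[C@@](/C=C/c2ccccc2)(CC)[C@](CC)(C(=O)O)[C@@H]2[C@@H]1[C@H](CC)C(=O)[C@H]2CC | target

Total step count: 11
Longest linear sequence: 11 steps (1 and 2 to 17; 9 and 12 enter as purchased reagents)

Steps most likely to fail

(a) Step 10. Residual ylide may olefinate the freshly formed enal before it cyclises, and at the temperature needed to join two fully substituted carbons the endo and facial preferences may erode. The fallback sets out from 14 and comes back at 16. Aldehyde 14 is olefinated at room temperature with ethyl 2-(triphenylphosphoranylidene)butanoate to the isolable ethyl tetraenoate F1, whose ester is too poor a dienophile to cyclise at that temperature and which can be freed of geometric isomers. iBu2AlH at −78 °C then reduces it to the allylic alcohol F2. MnO2 in CH2Cl2 unveils enal 15 with no ylide present, and Me2AlCl at −78 °C (Lewis acid-promoted intramolecular Diels–Alder reaction, which strengthens the formyl-endo preference) closes it to 16.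

(b) Step 11. Oxidation of the hindered neopentyl aldehyde may be slow, leaving time for oxidative damage to the styryl group or, once the silyl ether has fallen off, for lactol formation and oxidation to a lactone. The fallback sets out from 16 and comes back at 17. Pinnick oxidation (NaClO2, NaH2PO4, 2-methylbut-2-ene, tBuOH/H2O) converts the aldehyde to the silyl ether acid F3 while the alcohol is still masked. HF·pyridine in THF removes the silyl group to give the hydroxy acid F4, and Dess–Martin periodinane oxidises the alcohol to the ketone 17.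

(c) Step 7. The second olefination of the hindered α-ethyl enal is slow, and prolonged heating with the basic ylide may epimerise C4 of 10 through dienolisation or lead to over-homologation. The fallback sets out from 10 and comes back at 13, bypassing 11 and step 8. Dibromo-olefination of 10 (CBr4, PPh3, Et3N, CH2Cl2, 0 °C; first stage of the Corey–Fuchs sequence) gives the 1,1-dibromodiene F5. A trans-selective Suzuki coupling with (E)-2-phenylethenylboronic acid (Pd2(dba)3, tris(2-furyl)phosphine, Cs2CO3, aqueous dioxane) replaces the bromine trans to the chain and gives the (7Z)-bromotriene F6. Negishi coupling with EtZnCl (Pd(PtBu3)2, THF) then installs the ethyl group with retention to give 13.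

Further compounds
F1 | step 10 | ethyl (2E,4S,5S,6S,7E,9E,11E)-2,4,6,8,10-pentaethyl-12-phenyl-5-(triethylsilyloxy)dodeca-2,7,9,11-tetraenoate | c1ccccc1/C=C/C(CC)=C/C(CC)=C/[C@H](CC)[C@H](O[Si](CC)(CC)CC)[C@@H](CC)/C=C(\CC)C(=O)OCC
F2 | step 10 | (2E,4S,5S,6S,7E,9E,11E)-2,4,6,8,10-pentaethyl-12-phenyl-5-(triethylsilyloxy)dodeca-2,7,9,11-tetraen-1-ol | c1ccccc1/C=C/C(CC)=C/C(CC)=C/[C@H](CC)[C@H](O[Si](CC)(CC)CC)[C@@H](CC)/C=C(\CC)CO
F3 | step 11 | (1S,2S,3S,3aR,4R,5S,7aR)-1,3,4,5,7-pentaethyl-5-[(E)-2-phenylethenyl]-2-(triethylsilyloxy)-2,3,3a,4,5,7a-hexahydro-1H-indene-4-carboxylic acid | CCC1=C[C@@](/C=C/c2ccccc2)(CC)[C@](CC)(C(=O)O)[C@@H]2[C@@H]1[C@H](CC)[C@H](O[Si](CC)(CC)CC)[C@H]2CC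
F4 | step 11 | (1S,2S,3S,3aR,4R,5S,7aR)-1,3,4,5,7-pentaethyl-2-hydroxy-5-[(E)-2-phenylethenyl]-2,3,3a,4,5,7a-hexahydro-1H-indene-4-carboxylic acid | CCC1=C[C@@](/C=C/c2ccccc2)(CC)[C@](CC)(C(=O)O)[C@@H]2[C@@H]1[C@H](CC)[C@H](O)[C@H]2CC
F5 | step 7 | (2R,3S,4S,5E)-8,8-dibromo-2,4,6-triethyl-N-methoxy-N-methyl-3-(triethylsilyloxy)octa-5,7-dienamide | BrC(Br)=C/C(CC)=C/[C@H](CC)[C@H](O[Si](CC)(CC)CC)[C@@H](CC)C(=O)N(C)OC
F6 | step 7 | (2R,3S,4S,5E,7Z,9E)-8-bromo-2,4,6-triethyl-N-methoxy-N-methyl-10-phenyl-3-(triethylsilyloxy)deca-5,7,9-trienamide | c1ccccc1/C=C/C(Br)=C/C(CC)=C/[C@H](CC)[C@H](O[Si](CC)(CC)CC)[C@@H](CC)C(=O)N(C)OC
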